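Plan
1. Locants (cyclobuta[a]indene core): C1 is the CH bearing the catechol ring, C2 is CMe2, C2a and C7b are the ring-fusion CH groups (C7b sits on aromatic ring A), C3 is the benzylic CH2, and C3a is the ring A carbon bonded to C3. The 2,2-dimethyl-2H-pyran ring is fused to ring A at C6 (oxygen) and C7.
2. Enabling feature: C2a carries the one-carbon branch C3 and is bonded directly to the quaternary C2. C3 can therefore be placed as a carbonyl between C2a and C2 of a cyclopentanone, and the 2-diazo derivative of that ketone expels C3 as an exocyclic ketene at the moment C2 shifts onto C2a.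
3. Cuts in retrosynthetic order: the catechol protecting groups, C3=O back from CH2, C3–C3a (Friedel–Crafts acylation), C2–C2a (Wolff contraction), C7b–ring A (conjugate addition), one C2–CH3, and C1–catechol aryl (asymmetric conjugate addition to 2-methylcyclopent-2-enone).
4. Forward order of rings: the pyran ring is closed first, on the separate ring A bromide. The purchased five-membered carbocycle then receives both aryl groups and is contracted to the cyclobutane. The ring C2a–C3–C3a–C7a–C7b closes last.
5. Stereochemistry: C1 comes from the (S)-BINAP–rhodium catalyst, C7b from addition anti to the C1 aryl group, and C2a from kinetic protonation of the ester enol on the face away from ring A. The cis ring fusion then holds C2a.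

Key step: step 11

Remark: (S)-BINAP is assumed to induce the same sense on 2-methylcyclopent-2-enone as on cyclopent-2-enone, (S) at the aryl-bearing carbon. Fused compounds are named on the core locants above, with "pyrano" standing for the fused 2,2-dimethyl-2H-pyran ring.

Step 1
Reactants: 1 4-bromobenzene-1,2-diol
Product: 2 4-bromo-1,2-bis(methoxymethoxy)benzene
Conditions: MOMCl (2.5 equiv), iPr2NEt (3 equiv), CH2Cl2, 0 to 25 °C
Reagents that add atoms: chloromethyl methyl ether, COCCl
Why: Double O-alkylation of the catechol with the reactive chloromethyl ether (Williamson-type acetal ether formation) masks both phenols as groups that tolerate organometallic reagents, strong base and visible light and that can be removed at the end without Brønsted acid.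

Step 2
Reactants: 2 4-bromo-1,2-bis(methoxymethoxy)benzene
Product: 5 [3,4-bis(methoxymethoxy)phenyl]boronic acid, via aryllithium 3 (not isolated), via lithium aryltriisopropoxyborate 4 (not isolated)
Conditions: n-BuLi, THF, −78 °C; B(OiPr)3, −78 to 0 °C; AcOH, H2O
Reagents that add atoms: triisopropyl borate, CC(C)OB(OC(C)C)OC(C)C; water, O
Why: Bromine–lithium exchange at −78 °C is faster than lithiation ortho to the OMOM groups, and trapping the aryllithium with the borate ester followed by weakly acidic hydrolysis is the standard lithiation–borylation route to arylboronic acids.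

Step 3
Reactants: 5 [3,4-bis(methoxymethoxy)phenyl]boronic acid; 6 2-methylcyclopent-2-en-1-one
Product: 7 (2R,3S)-3-[3,4-bis(methoxymethoxy)phenyl]-2-methylcyclopentan-1-one
Conditions: 5 (2.5 equiv), [RhCl(C2H4)2]2 (2.5 mol %), (S)-BINAP (6 mol %), KOH (0.5 equiv), dioxane/H2O 10:1, 60 °C
Reagents that add atoms: none
Why: Hayashi–Miyaura asymmetric 1,4-addition, in which the aryl–rhodium species carrying (S)-BINAP inserts the enone on the face that leads to (S)-3-arylcyclopentanones and so sets the future C1, while the adjacent methyl-bearing centre settles trans under the basic conditions and is erased in step 4.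

Step 4
Reactants: 7 (2R,3S)-3-[3,4-bis(methoxymethoxy)phenyl]-2-methylcyclopentan-1-one
Product: 9 (3R)-3-[3,4-bis(methoxymethoxy)phenyl]-2,2-dimethylcyclopentan-1-one, via potassium enolate 8 (not isolated)
Conditions: KOtBu (1.05 equiv), tBuOH/THF, 25 °C; MeI (1.2 equiv), 0 °C
Reagents that add atoms: iodomethane, CI
Why: Enolate alkylation under equilibrating conditions runs through the tetrasubstituted enolate that is strongly preferred for 2-methylcyclopentanones, so the second methyl group enters at the carbon next to the aryl-bearing centre and builds the quaternary C2 without touching the existing stereocentre.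

Step 5
Reactants: 9 (3R)-3-[3,4-bis(methoxymethoxy)phenyl]-2,2-dimethylcyclopentan-1-one
Product: 12 (4R)-4-[3,4-bis(methoxymethoxy)phenyl]-5,5-dimethylcyclopent-2-en-1-one, via lithium enolate 10 (not isolated), via trimethylsilyl enol ether 11 (not isolated)
Conditions: LiN(iPr)2, Me3SiCl, THF, −78 °C; then Pd(OAc)2 (10 mol %), O2 (1 atm), DMSO, 25 °C
Reagents that add atoms: none
Why: The Saegusa–Ito oxidation in its aerobic catalytic form works here because only one α-position can be enolised, the silyl enol ether passes to an oxa-π-allyl complex of divalent palladium that undergoes β-hydride elimination, and the neutral medium does not deprotonate the benzylic γ-stereocentre of the enone.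

Step 6
Reactants: 13 1-bromo-3,5-dimethoxybenzene
Product: 15 2-bromo-4,6-dimethoxybenzaldehyde, via iminium chloride 14 (not isolated)
Conditions: POCl3, DMF, 0 to 90 °C; then H2O, NaOAc
Reagents that add atoms: N,N-dimethylformamide, CN(C)C=O; water, O
Why: Vilsmeier–Haack formylation of this bromide is known to go para to one methoxy group and ortho to the other, next to bromine, rather than into the crowded site between the two methoxy groups.

Step 7
Reactants: 15 2-bromo-4,6-dimethoxybenzaldehyde
Product: 17 2-bromo-6-hydroxy-4-methoxybenzaldehyde, via aryloxydichloroborane 16 (not isolated)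
Conditions: BCl3 (1.2 equiv), CH2Cl2, −78 to 0 °C; then H2O
Reagents that add atoms: none
Why: BCl3 binds between the aldehyde oxygen and the ortho methoxy oxygen, so chelation-directed ether cleavage removes only that methyl group and leaves the para methoxy group, the future ring A methyl ether.

Step 8
Reactants: 17 2-bromo-6-hydroxy-4-methoxybenzaldehyde; 18 (2-methylprop-1-en-1-yl)magnesium bromide
Product: 21 5-bromo-7-methoxy-2,2-dimethyl-2H-chromene, via benzylic alcohol 19 (not isolated), via o-quinone methide 20 (not isolated)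
Conditions: 18 (2.5 equiv), THF, 0 °C; aq. NH4Cl; then PPTS (5 mol %), toluene, 80 °C
Reagents that add atoms: none
Why: 1,2-Addition of the alkenyl Grignard reagent gives an o-hydroxybenzylic allylic alcohol that loses water to an o-quinone methide, and oxa-6π electrocyclisation of this species closes the 2,2-dimethyl-2H-pyran ring with bromine fixed at C5 of the chromene, so no regiochemical choice arises.

Step 9
Reactants: 21 5-bromo-7-methoxy-2,2-dimethyl-2H-chromene; 12 (4R)-4-[3,4-bis(methoxymethoxy)phenyl]-5,5-dimethylcyclopent-2-en-1-one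
Product: 24 (3R,4R)-3-[3,4-bis(methoxymethoxy)phenyl]-4-(7-methoxy-2,2-dimethyl-2H-chromen-5-yl)-2,2-dimethylcyclopentan-1-one, via arylmagnesium bromide 22 (not isolated), via trimethylsilyl enol ether 23 (not isolated)
Conditions: 21 (1.5 equiv), Mg turnings, THF, 45 °C; then 12, CuBr·SMe2 (15 mol %), Me3SiCl (2.5 equiv), THF, −78 to −40 °C; then 10% aq. citric acid, 25 °C
Reagents that add atoms: none
Why: Copper-catalysed conjugate addition of an aryl Grignard reagent accelerated by Me3SiCl is fast at low temperature even on hindered cyclopentenones, so γ-deprotonation does not compete, and the aryl group enters anti to the neighbouring catechol aryl group, which sets C7b trans to C1.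

Step 10
Reactants: 24 (3R,4R)-3-[3,4-bis(methoxymethoxy)phenyl]-4-(7-methoxy-2,2-dimethyl-2H-chromen-5-yl)-2,2-dimethylcyclopentan-1-one
Product: 27 (3R,4R)-4-[3,4-bis(methoxymethoxy)phenyl]-2-diazo-3-(7-methoxy-2,2-dimethyl-2H-chromen-5-yl)-5,5-dimethylcyclopentan-1-one, via lithium enolate 25 (not isolated), via trifluoroacetyl ketone 26 (not isolated)
Conditions: LiN(SiMe3)2, THF, −78 °C; CF3CO2CH2CF3; cold 5% aq. HCl; then 4-AcNHC6H4SO2N3, Et3N, H2O, MeCN, 25 °C
Reagents that add atoms: 4-acetamidobenzenesulfonyl azide, CC(=O)Nc1ccc(cc1)S(=O)(=O)N=[N+]=[N-]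
Why: This is the detrifluoroacetylative variant of the Regitz diazo transfer, in which the single enolisable position is first activated as the trifluoroacetyl ketone and the sulfonyl azide then delivers N2 with loss of the trifluoroacetyl group as the N-acylsulfonamide, leaving both stereocentres untouched.

Step 11
Reactants: 27 (3R,4R)-4-[3,4-bis(methoxymethoxy)phenyl]-2-diazo-3-(7-methoxy-2,2-dimethyl-2H-chromen-5-yl)-5,5-dimethylcyclopentan-1-one
Product: 30 methyl (1S,3S,4S)-3-[3,4-bis(methoxymethoxy)phenyl]-4-(7-methoxy-2,2-dimethyl-2H-chromen-5-yl)-2,2-dimethylcyclobutane-1-carboxylate, via ketene 28 (not isolated), via ester enol 29 (not isolated)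
Conditions: blue LEDs (λmax 440 nm), MeOH/THF 4:1, 0 °C, argon
Reagents that add atoms: methanol, CO
Why: Excitation of the n–π* band of the s-cis-locked diazo ketone expels N2 while the C2–C3 bond shifts to the diazo carbon, so C2–C2a forms in concert and C3 leaves the ring as ketene 28, which adds methanol to give enol 29 and, after C-protonation, ester 30. The closest known reaction is the photochemical Wolff ring contraction of cyclic 2-diazo ketones, which is documented for 2-diazo-5,5-dimethylcyclopentanone, where the same kind of quaternary carbon migrates. The cyclobutane arises by a 1,2-shift (contraction of the five-membered ring to the four-membered one) and not by cyclisation of a chain, so C1 and C7b pass through untouched and the aryl groups stay trans. The one new stereocentre, C2a, is set in the ketonisation of 29, where the proton should arrive on the face opposite the adjacent ring A aryl group (kinetic protonation of an exocyclic enol), which leaves the ester cis to ring A as the later ring closure demands. Migration is unambiguous because C2 is the only carbon on the carbonyl besides the diazo carbon, and the competing 1,2-hydride shift from C7b and O–H insertion are free-carbene reactions that the concerted path from the locked s-cis geometry avoids. Light above 420 nm is absorbed by the diazo ketone alone, which spares the 2H-chromene its ultraviolet electrocyclic ring opening.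

Step 12
Reactants: 30 methyl (1S,3S,4S)-3-[3,4-bis(methoxymethoxy)phenyl]-4-(7-methoxy-2,2-dimethyl-2H-chromen-5-yl)-2,2-dimethylcyclobutane-1-carboxylate
Product: 32 (1S,3S,4S)-3-[3,4-bis(methoxymethoxy)phenyl]-4-(7-methoxy-2,2-dimethyl-2H-chromen-5-yl)-2,2-dimethylcyclobutane-1-carboxylic acid, via trimethylstannyl ester 31 (not isolated)
Conditions: Me3SnOH (6 equiv), ClCH2CH2Cl, 75 °C; then 0.1 M aq. HCl wash
Reagents that add atoms: trimethyltin hydroxide, C[Sn](C)(C)O
Why: Trimethyltin hydroxide cleaves hindered methyl esters by tin-assisted acyl substitution in a nearly neutral medium, which avoids enolisation at C2a and thus epimerisation to the more stable trans acid that hot aqueous hydroxide could cause.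

Step 13
Reactants: 32 (1S,3S,4S)-3-[3,4-bis(methoxymethoxy)phenyl]-4-(7-methoxy-2,2-dimethyl-2H-chromen-5-yl)-2,2-dimethylcyclobutane-1-carboxylic acid
Product: 34 (1S,2aS,7bS)-1-[3,4-bis(methoxymethoxy)phenyl]-4-methoxy-2,2-dimethyl-6,7-pyrano-1,2,2a,7b-tetrahydro-3H-cyclobuta[a]inden-3-one, via acyl trifluoroacetate 33 (not isolated)
Conditions: (CF3CO)2O (1.3 equiv), CH2Cl2 (0.02 M), 0 °C; aq. NaHCO3
Reagents that add atoms: none
Why: Intramolecular Friedel–Crafts acylation through the acyl trifluoroacetate should succeed because C3a is the only free ring A position within reach, lies ortho to the methoxy group and para to the pyran oxygen, and is nucleophilic enough to react at 0 °C in dilute solution where chromene and MOM ethers tolerate the released CF3CO2H, and because closure of cis-2-arylcyclobutanecarboxylic acids to cyclobuta[a]indenones is a known reaction.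

Step 14
Reactants: 34 (1S,2aS,7bS)-1-[3,4-bis(methoxymethoxy)phenyl]-4-methoxy-2,2-dimethyl-6,7-pyrano-1,2,2a,7b-tetrahydro-3H-cyclobuta[a]inden-3-one
Product: 35 4-methylbenzenesulfonohydrazone of ketone 34
Conditions: TsNHNH2 (2 equiv), EtOH, 70 °C
Reagents that add atoms: 4-methylbenzenesulfonohydrazide, Cc1ccc(cc1)S(=O)(=O)NN
Why: Condensation of the aryl ketone with tosylhydrazine prepares a deoxygenation that needs neither a cyclobutylcarbinyl cation at C3 nor strong acid, and C2a is safe because only the cis ring fusion is viable.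

Step 15
Reactants: 35 4-methylbenzenesulfonohydrazone of ketone 34
Product: 38 (1S,2aS,7bR)-1-[3,4-bis(methoxymethoxy)phenyl]-4-methoxy-2,2-dimethyl-6,7-pyrano-2,2a,3,7b-tetrahydro-1H-cyclobuta[a]indene, via N-boryl tosylhydrazine 36 (not isolated), via alkyldiazene 37 (not isolated)
Conditions: catecholborane (3 equiv), CHCl3, −10 to 0 °C; then NaOAc·3H2O, 60 °C
Reagents that add atoms: none
Why: In this catecholborane variant of the Caglioti reaction the borane adds hydride to the C=N bond, acetate then eliminates sulfinate, and the alkyldiazene loses N2 to leave the C3 methylene group under conditions too mild for hydroboration of the chromene double bond.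

Step 16
Reactants: 38 (1S,2aS,7bR)-1-[3,4-bis(methoxymethoxy)phenyl]-4-methoxy-2,2-dimethyl-6,7-pyrano-2,2a,3,7b-tetrahydro-1H-cyclobuta[a]indene
Product: 40 CNP0207533.1 (1S,2aS,7bR)-1-(3,4-dihydroxyphenyl)-4-methoxy-2,2-dimethyl-6,7-pyrano-2,2a,3,7b-tetrahydro-1H-cyclobuta[a]indene, via bis(trimethylsilyl) ether 39 (not isolated)
Conditions: Me3SiOTf (5 equiv), 2,2'-bipyridyl (7 equiv), MeCN, 0 to 25 °C; then degassed H2O, 25 °C
Reagents that add atoms: none
Why: The Me3SiOTf–2,2'-bipyridyl pair converts aryl MOM ethers into aryl silyl ethers in a buffered aprotic medium and water then frees the phenols, so the acid-sensitive electron-rich chromene, the ring A methyl ether and the three stereocentres stay intact.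

Compound list
1 | 4-bromobenzene-1,2-diol | Oc1ccc(Br)cc1O | starting material
2 | 4-bromo-1,2-bis(methoxymethoxy)benzene | COCOc1ccc(Br)cc1OCOC | intermediate
3 | [3,4-bis(methoxymethoxy)phenyl]lithium | [Li]c1ccc(OCOC)c(OCOC)c1 | intermediate
4 | lithium [3,4-bis(methoxymethoxy)phenyl]tris(propan-2-yloxy)borate | [Li+].CC(C)O[B-](OC(C)C)(OC(C)C)c1ccc(OCOC)c(OCOC)c1 | intermediate
5 | [3,4-bis(methoxymethoxy)phenyl]boronic acid | COCOc1ccc(cc1OCOC)B(O)O | intermediate
6 | 2-methylcyclopent-2-en-1-one | CC1=CCCC1=O | starting material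
7 | (2R,3S)-3-[3,4-bis(methoxymethoxy)phenyl]-2-methylcyclopentan-1-one (trans; any C2 epimer converges in step 4) | O=C1CC[C@H](c2ccc(OCOC)c(OCOC)c2)[C@H]1C | intermediate
8 | potassium (3R)-3-[3,4-bis(methoxymethoxy)phenyl]-2-methylcyclopent-1-en-1-olate | [K+].[O-]C1=C(C)[C@@H](c2ccc(OCOC)c(OCOC)c2)CC1 | intermediate
9 | (3R)-3-[3,4-bis(methoxymethoxy)phenyl]-2,2-dimethylcyclopentan-1-one | O=C1CC[C@H](c2ccc(OCOC)c(OCOC)c2)C1(C)C | intermediate
10 | lithium (4R)-4-[3,4-bis(methoxymethoxy)phenyl]-5,5-dimethylcyclopent-1-en-1-olate | [Li+].[O-]C1=CC[C@H](c2ccc(OCOC)c(OCOC)c2)C1(C)C | intermediate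
11 | {[(4R)-4-[3,4-bis(methoxymethoxy)phenyl]-5,5-dimethylcyclopent-1-en-1-yl]oxy}trimethylsilane | C[Si](C)(C)OC1=CC[C@H](c2ccc(OCOC)c(OCOC)c2)C1(C)C | intermediate
12 | (4R)-4-[3,4-bis(methoxymethoxy)phenyl]-5,5-dimethylcyclopent-2-en-1-one | O=C1C=C[C@H](c2ccc(OCOC)c(OCOC)c2)C1(C)C | intermediate
13 | 1-bromo-3,5-dimethoxybenzene | COc1cc(Br)cc(OC)c1 | starting material
14 | [(2-bromo-4,6-dimethoxyphenyl)methylidene]dimethylammonium chloride | COc1cc(Br)c(C=[N+](C)C)c(OC)c1.[Cl-] | intermediate
15 | 2-bromo-4,6-dimethoxybenzaldehyde | COc1cc(Br)c(C=O)c(OC)c1 | intermediate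
16 | (3-bromo-2-formyl-5-methoxyphenoxy)dichloroborane | COc1cc(Br)c(C=O)c(OB(Cl)Cl)c1 | intermediate
17 | 2-bromo-6-hydroxy-4-methoxybenzaldehyde | COc1cc(O)c(C=O)c(Br)c1 | intermediate
18 | (2-methylprop-1-en-1-yl)magnesium bromide | CC(C)=C[Mg]Br | starting material
19 | 3-bromo-2-(1-hydroxy-3-methylbut-2-en-1-yl)-5-methoxyphenol | COc1cc(O)c(C(O)C=C(C)C)c(Br)c1 | intermediate
20 | 5-bromo-3-methoxy-6-(3-methylbut-2-en-1-ylidene)cyclohexa-2,4-dien-1-one | COC1=CC(=O)C(=CC=C(C)C)C(Br)=C1 | intermediate
21 | 5-bromo-7-methoxy-2,2-dimethyl-2H-chromene | COc1cc(Br)c2C=CC(C)(C)Oc2c1 | intermediate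
22 | (7-methoxy-2,2-dimethyl-2H-chromen-5-yl)magnesium bromide | COc1cc([Mg]Br)c2C=CC(C)(C)Oc2c1 | intermediate
23 | trimethylsilyl enol ether of 24 (trans-diaryl, configuration as in 24) | C[Si](C)(C)OC1=C[C@@H](c2cc(OC)cc3OC(C)(C)C=Cc23)[C@H](c2ccc(OCOC)c(OCOC)c2)C1(C)C | intermediate
24 | (3R,4R)-3-[3,4-bis(methoxymethoxy)phenyl]-4-(7-methoxy-2,2-dimethyl-2H-chromen-5-yl)-2,2-dimethylcyclopentan-1-one | O=C1C[C@@H](c2cc(OC)cc3OC(C)(C)C=Cc23)[C@H](c2ccc(OCOC)c(OCOC)c2)C1(C)C | intermediate
25 | lithium enolate of 24 (configuration as in 24) | [Li+].[O-]C1=C[C@@H](c2cc(OC)cc3OC(C)(C)C=Cc23)[C@H](c2ccc(OCOC)c(OCOC)c2)C1(C)C | intermediate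
26 | 5-(trifluoroacetyl) derivative of 24 (largely enolised, aryl-bearing centres as in 24) | O=C1C(C(=O)C(F)(F)F)[C@@H](c2cc(OC)cc3OC(C)(C)C=Cc23)[C@H](c2ccc(OCOC)c(OCOC)c2)C1(C)C | intermediate
27 | (3R,4R)-4-[3,4-bis(methoxymethoxy)phenyl]-2-diazo-3-(7-methoxy-2,2-dimethyl-2H-chromen-5-yl)-5,5-dimethylcyclopentan-1-one | [N-]=[N+]=C1[C@@H](c2cc(OC)cc3OC(C)(C)C=Cc23)[C@H](c2ccc(OCOC)c(OCOC)c2)C(C)(C)C1=O | intermediate
28 | cyclobutylidene ketene (C3=C2a exocyclic, aryl groups trans as in 27) | O=C=C1[C@@H](c2cc(OC)cc3OC(C)(C)C=Cc23)[C@H](c2ccc(OCOC)c(OCOC)c2)C1(C)C | intermediate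
29 | ester enol, methanol adduct of 28 | COC(O)=C1[C@@H](c2cc(OC)cc3OC(C)(C)C=Cc23)[C@H](c2ccc(OCOC)c(OCOC)c2)C1(C)C | intermediate
30 | methyl (1S,3S,4S)-3-[3,4-bis(methoxymethoxy)phenyl]-4-(7-methoxy-2,2-dimethyl-2H-chromen-5-yl)-2,2-dimethylcyclobutane-1-carboxylate (ester cis to ring A, aryl groups trans) | COC(=O)[C@H]1[C@@H](c2cc(OC)cc3OC(C)(C)C=Cc23)[C@H](c2ccc(OCOC)c(OCOC)c2)C1(C)C | intermediate
31 | trimethylstannyl ester of 32 | C[Sn](C)(C)OC(=O)[C@H]1[C@@H](c2cc(OC)cc3OC(C)(C)C=Cc23)[C@H](c2ccc(OCOC)c(OCOC)c2)C1(C)C | intermediate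
32 | (1S,3S,4S)-3-[3,4-bis(methoxymethoxy)phenyl]-4-(7-methoxy-2,2-dimethyl-2H-chromen-5-yl)-2,2-dimethylcyclobutane-1-carboxylic acid | OC(=O)[C@H]1[C@@H](c2cc(OC)cc3OC(C)(C)C=Cc23)[C@H](c2ccc(OCOC)c(OCOC)c2)C1(C)C | intermediate
33 | mixed anhydride of 32 and trifluoroacetic acid | O=C(OC(=O)C(F)(F)F)[C@H]1[C@@H](c2cc(OC)cc3OC(C)(C)C=Cc23)[C@H](c2ccc(OCOC)c(OCOC)c2)C1(C)C | intermediate
34 | (1S,2aS,7bS)-1-[3,4-bis(methoxymethoxy)phenyl]-4-methoxy-2,2-dimethyl-6,7-pyrano-1,2,2a,7b-tetrahydro-3H-cyclobuta[a]inden-3-one | COc1cc2c(c3c1C(=O)[C@H]1[C@@H]3[C@H](c3ccc(OCOC)c(OCOC)c3)C1(C)C)C=CC(C)(C)O2 | intermediate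
35 | 4-methylbenzenesulfonohydrazone of 34 (1S,2aS,7bS) | COc1cc2c(c3c1C(=NNS(=O)(=O)c4ccc(C)cc4)[C@H]1[C@@H]3[C@H](c3ccc(OCOC)c(OCOC)c3)C1(C)C)C=CC(C)(C)O2 | intermediate
36 | N-(1,3,2-benzodioxaborol-2-yl)-N'-tosylhydrazine at C3 (hydride adduct of 35) | COc1cc2c(c3c1C(N(NS(=O)(=O)c4ccc(C)cc4)B4Oc5ccccc5O4)[C@H]1[C@@H]3[C@H](c3ccc(OCOC)c(OCOC)c3)C1(C)C)C=CC(C)(C)O2 | intermediate
37 | C3 alkyldiazene | COc1cc2c(c3c1C(N=N)[C@H]1[C@@H]3[C@H](c3ccc(OCOC)c(OCOC)c3)C1(C)C)C=CC(C)(C)O2 | intermediate
38 | (1S,2aS,7bR)-1-[3,4-bis(methoxymethoxy)phenyl]-4-methoxy-2,2-dimethyl-6,7-pyrano-2,2a,3,7b-tetrahydro-1H-cyclobuta[a]indene | COc1cc2c(c3c1C[C@H]1[C@@H]3[C@H](c3ccc(OCOC)c(OCOC)c3)C1(C)C)C=CC(C)(C)O2 | intermediate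
39 | bis(trimethylsilyl) ether of 40 | COc1cc2c(c3c1C[C@H]1[C@@H]3[C@H](c3ccc(O[Si](C)(C)C)c(O[Si](C)(C)C)c3)C1(C)C)C=CC(C)(C)O2 | intermediate
40 | CNP0207533.1, (1S,2aS,7bR)-1-(3,4-dihydroxyphenyl)-4-methoxy-2,2-dimethyl-6,7-pyrano-2,2a,3,7b-tetrahydro-1H-cyclobuta[a]indene | COc1cc2c(c3c1C[C@H]1[C@@H]3[C@H](c3ccc(O)c(O)c3)C1(C)C)C=CC(C)(C)O2 | target

Total step count: 16.
Longest linear sequence: 13 steps (steps 1–5 and 9–16, from 4-bromobenzene-1,2-diol). Steps 6–8 form the convergent ring A branch.

Steps most likely to fail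

Step 3. Insertion of the α-methyl-substituted enone into the aryl–rhodium bond may be so slow that hydrolytic protodeboronation uses up the aryl donor. The fallback sets out from 3 (made from 2 as in step 2) and 6 and comes back at 9.
- ZnCl2 in THF transmetallates 3 to [3,4-bis(methoxymethoxy)phenyl]zinc chloride F1.
- F1 is added to 6 with [RhCl(C2H4)2]2 and (S)-BINAP in THF at 20 °C in the presence of Me3SiCl. This is the aprotic form of the rhodium-catalysed 1,4-addition: no proton source can destroy the aryl donor, and silylation of the rhodium enolate drives turnover.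
- It should give the tetrasubstituted {[(3R)-3-[3,4-bis(methoxymethoxy)phenyl]-2-methylcyclopent-1-en-1-yl]oxy}trimethylsilane F2.
- MeLi in THF cleaves the O–Si bond to the regiodefined lithium (3R)-3-aryl-2-methylcyclopent-1-en-1-olate F3, and MeI then gives 9.
- Steps 3 and 4 are both replaced, so the regiochemical question of step 4 disappears.

Step 11. The ketonisation of enol 29 may show poor facial selectivity, so that much of the material ends as the C2a epimer, which cannot close the five-membered ring. The fallback sets out from 27 and comes back at 30.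
- The photolysis is run as described, and the epimeric methyl (1R,3S,4S)-cyclobutanecarboxylate F4 is separated from 30.
- F4 is deprotonated with LiN(iPr)2 in THF at −78 °C to the planar lithium ester enolate F5 and quenched at that temperature with 2,6-di-tert-butyl-4-methylphenol.
- Stereocontrol thereby moves from solvent-mediated proton transfer during the photolysis to a separate contra-thermodynamic protonation, by a donor too large to pass the ring A aryl group.
- Unconverted F4 can be recycled.

Step 13. The acid released in the acylation may start cationic oligomerisation of the electron-rich chromene double bond or loss of a MOM group before ring closure is complete, and the anhydride may trifluoroacetylate ring A. The fallback sets out from 30 and comes back at 34, bypassing 32.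
- Aminolysis with Me2AlNMe2 (from AlMe3 and Me2NH·HCl, toluene, 80 °C) gives the (1S,3S,4S)-N,N-dimethylcyclobutanecarboxamide F6.
- Tf2O and 2-chloropyridine in CH2Cl2 (−78 to 0 °C) convert it into the O-triflyliminium triflate F7.
- F7 attacks C3a in an intramolecular Vilsmeier–Haack-type cyclisation to the cyclic iminium triflate F8, and aqueous NaHCO3 hydrolyses F8 to 34.
- The electrophile is an iminium ion in a pyridine-buffered medium, so no free strong acid meets the chromene or the acetals.

Further compounds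
F1 | step 3 | [3,4-bis(methoxymethoxy)phenyl]zinc chloride | Cl[Zn]c1ccc(OCOC)c(OCOC)c1
F2 | step 3 | {[(3R)-3-[3,4-bis(methoxymethoxy)phenyl]-2-methylcyclopent-1-en-1-yl]oxy}trimethylsilane | C[Si](C)(C)OC1=C(C)[C@@H](c2ccc(OCOC)c(OCOC)c2)CC1
F3 | step 3 | lithium (3R)-3-[3,4-bis(methoxymethoxy)phenyl]-2-methylcyclopent-1-en-1-olate | [Li+].[O-]C1=C(C)[C@@H](c2ccc(OCOC)c(OCOC)c2)CC1
F4 | step 11 | methyl (1R,3S,4S)-3-[3,4-bis(methoxymethoxy)phenyl]-4-(7-methoxy-2,2-dimethyl-2H-chromen-5-yl)-2,2-dimethylcyclobutane-1-carboxylate | COC(=O)[C@@H]1[C@@H](c2cc(OC)cc3OC(C)(C)C=Cc23)[C@H](c2ccc(OCOC)c(OCOC)c2)C1(C)C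
F5 | step 11 | lithium enolate of esters F4 and 30 | [Li+].COC([O-])=C1[C@@H](c2cc(OC)cc3OC(C)(C)C=Cc23)[C@H](c2ccc(OCOC)c(OCOC)c2)C1(C)C
F6 | step 13 | (1S,3S,4S)-3-[3,4-bis(methoxymethoxy)phenyl]-4-(7-methoxy-2,2-dimethyl-2H-chromen-5-yl)-N,N,2,2-tetramethylcyclobutane-1-carboxamide | CN(C)C(=O)[C@H]1[C@@H](c2cc(OC)cc3OC(C)(C)C=Cc23)[C@H](c2ccc(OCOC)c(OCOC)c2)C1(C)C
F7 | step 13 | O-triflyliminium triflate of F6 | C[N+](C)=C(OS(=O)(=O)C(F)(F)F)[C@H]1[C@@H](c2cc(OC)cc3OC(C)(C)C=Cc23)[C@H](c2ccc(OCOC)c(OCOC)c2)C1(C)C.[O-]S(=O)(=O)C(F)(F)F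
F8 | step 13 | C3 N,N-dimethyliminium triflate corresponding to ketone 34 | COc1cc2c(c3c1C(=[N+](C)C)[C@H]1[C@@H]3[C@H](c3ccc(OCOC)c(OCOC)c3)C1(C)C)C=CC(C)(C)O2.[O-]S(=O)(=O)C(F)(F)F
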